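**Plan**

- Cuts: C10–C11 (dienyllithium plus epoxy aldehyde); the oxirane back to a cis C1/C2 diol carbonate; C1–C6 and C2–C3 of ring B by a [4+2] cut; in the other half C7=C8 (Julia–Kocienski) and C1'–C2' of ring A (epoxy-polyene cyclisation of geranyl acetate).
- Enabling feature: ring B is a cyclohexene whose C4=C5 bond lies across the ring from the vicinal oxygen-bearing carbons C1 and C2, with C3–O and C6–O cis to each other and trans to the C1/C2 oxygens. This is the imprint of an out,out-1,4-dioxygenated butadiene on an acyl-substituted enediol carbonate.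
- Forward: ring B is closed first by the cycloaddition and its oxirane second by double inversion at C2; ring A is closed separately by radical cyclisation; the chain is joined at C7=C8 and last at C10–C11, then all silicon groups are removed.
- Stereochemistry: C1, C2, C3 and C6 come from the cycloaddition (relative from diene and dienophile geometry plus acyl-endo approach, absolute from the bis(oxazoline)–copper catalyst). C3' comes from Shi epoxidation and C1' from the chair-like cyclisation. C11 comes from Felkin–Anh addition, 7E from the olefination and 9Z from anti-carbomagnesiation.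

Key step: step 6

Remark: locants follow the target and are kept for all intermediates. Ring B is C1 (oxirane carbon bearing the chain), C2 (oxirane CH), C3 (CHOH), C4 (C–CH2OH), C5 (=CH), C6 (CHOH); the chain runs C11 (carbinol) to C7; ring A is C1' (CH bearing C7), C2' (CMe2), C3' (CHOH), C6' (C=CH2). The target is (1R,2S,3R,6S,11S,1'S,3'R,7E,9Z).
Remark: the diene is used with two of its three oxygens tied as a di-tert-butylsilylene; in open-chain terms it is a (1Z,3E)-1,4-bis(silyloxy)-2-(silyloxymethyl)buta-1,3-diene, the geometry in which both terminal oxygens point away from the central C–C bond.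
Remark: 1,3-dihydroxyacetone is supplied as its dimer, which reverts to the monomer in solution. TBS = tert-butyldimethylsilyl; t-Bu-box = 2,2'-(propane-2,2-diyl)bis(4-tert-butyl-4,5-dihydrooxazole).

**Route**

Step 1
Reactants: 1 1,3-dihydroxyacetone
Product: 2 2,2-di-tert-butyl-1,3,2-dioxasilinan-5-one
Conditions: t-Bu2Si(OTf)2, 2,6-lutidine, DMF, 0 °C → rt
Reagents that add atoms: di-tert-butylsilyl bis(trifluoromethanesulfonate), CC(C)(C)[Si](OS(=O)(=O)C(F)(F)F)(OS(=O)(=O)C(F)(F)F)C(C)(C)C
Why: Cyclic silylene formation from a 1,3-diol; the monomeric ketone is trapped as the six-membered dioxasilinane, the same silylation that converts dihydroxyacetone into its bis(silyl) ethers.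

Step 2
Reactants: 2 2,2-di-tert-butyl-1,3,2-dioxasilinan-5-one; 3 diethyl (cyanomethyl)phosphonate
Product: 4 2-(2,2-di-tert-butyl-1,3,2-dioxasilinan-5-ylidene)acetonitrile
Conditions: NaH, THF, 0 °C → rt
Reagents that add atoms: none
Why: Horner–Wadsworth–Emmons olefination of an activated α,α'-dioxygenated ketone; the ketone is symmetric, so no alkene geometry arises.

Step 3
Reactants: 4 2-(2,2-di-tert-butyl-1,3,2-dioxasilinan-5-ylidene)acetonitrile
Product: 6 2-(2,2-di-tert-butyl-1,3,2-dioxasilinan-5-ylidene)acetaldehyde, via N-aluminoimine 5 (not isolated)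
Conditions: i-Bu2AlH, toluene, −78 °C; then aq. tartaric acid, 0 °C
Reagents that add atoms: water, O
Why: Partial reduction of a conjugated nitrile by i-Bu2AlH stops at the N-aluminoimine, which is hydrolysed to the enal on mild acidic work-up (nitrile-to-aldehyde reduction).

Step 4
Reactants: 6 2-(2,2-di-tert-butyl-1,3,2-dioxasilinan-5-ylidene)acetaldehyde
Product: 7 2,2-di-tert-butyl-5-[(E)-2-(tert-butyldimethylsilyloxy)ethenyl]-4H-1,3,2-dioxasiline
Conditions: TBSOTf, Et3N, Et2O, 0 °C → rt
Reagents that add atoms: tert-butyldimethylsilyl trifluoromethanesulfonate, CC(C)(C)[Si](C)(C)OS(=O)(=O)C(F)(F)F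
Why: Soft dienolisation (γ-deprotonation of the O-silylated enal by Et3N); the s-trans enal should give the E enol silyl ether, and loss of a ring CH2 proton places the second enol ether inside the ring, where oxygen and the CH2O carbon are necessarily cis, so both terminal oxygens point outward.

Step 5
Reactants: 8 hydroxypyruvic acid; 9 oxazolidin-2-one
Product: 11 3-(2-oxo-1,3-dioxole-4-carbonyl)oxazolidin-2-one, via acyl imidazole 10 (not isolated)
Conditions: CDI (2.2 equiv), THF, 0 °C → rt; then 9, DBU (cat.), rt
Reagents that add atoms: 1,1'-carbonyldiimidazole, O=C(n1ccnc1)n1ccnc1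
Why: Carbonyldiimidazole converts the acid into the acyl imidazole and the α-hydroxy ketone, through its enol, into the cyclic enol carbonate (acyloin-to-dioxolone formation), and the acyl imidazole then N-acylates the oxazolidinone under amidine catalysis (azolide acyl transfer).

Step 6
Reactants: 7 2,2-di-tert-butyl-5-[(E)-2-(tert-butyldimethylsilyloxy)ethenyl]-4H-1,3,2-dioxasiline; 11 3-(2-oxo-1,3-dioxole-4-carbonyl)oxazolidin-2-one
Product: 12 ring B cycloadduct (imide on C1; cyclic carbonate on C1/C2; silylene on C3–O/C4–CH2O; TBS ether on C6)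
Conditions: [Cu{(R,R)-t-Bu-box}](SbF6)2 (10 mol %), CH2Cl2, −78 → −30 °C
Reagents that add atoms: none
Why: Proposed new method: a concerted, asynchronous suprafacial [4+2] cycloaddition between the electron-rich out,out-diene 7 and imide 11, held s-cis as a two-point chelate on square-planar divalent copper; the closest known reaction types are the copper–bis(oxazoline)-catalysed Diels–Alder reactions of acryloyl and β-acyloxyacryloyl oxazolidinones and the thermal addition of vinylene carbonate to (E,E)-1,4-diacyloxybutadienes, whereas an acyl dioxolone oxygenated at both alkene carbons has not been used in this way. Ring B closes in one intermolecular event by formation of C1–C6 and C2–C3. C3 and C6 become cis because both diene oxygens point outward (ring-locked enol ether at C3=C4, E enol silyl ether at C5=C6), C1 and C2 become cis because the dienophile is cyclic, and endo placement of the copper-bound acyl group puts the two carbonate oxygens on the face opposite the C3 and C6 oxygens. The absolute sense comes from the (R,R) ligand, whose tert-butyl groups should leave the Si face of the acyl-bearing carbon open. Regiochemistry (C6 to the acyl-bearing carbon, C3 to the β-carbon) is the para orientation relative to the oxymethyl-substituted C4, the diene terminus next to that carbon being the more nucleophilic and the quaternary centre forming at the less hindered terminus; the ring oxygen on the α-carbon is tied back in the dioxolone, so the planar chelate that activates the dienophile stays accessible.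

Step 7
Reactants: 12 ring B cycloadduct
Product: 13 methyl ester cis-1,2-diol (C1–OH and C2–OH on the face opposite C3–O and C6–O)
Conditions: K2CO3 (cat.), MeOH, 0 °C → rt
Reagents that add atoms: methanol, CO
Why: Base-catalysed methanolysis (transesterification) cleaves both the cyclic carbonate and the imide and releases the oxazolidinone; C1 carries no hydrogen, so neither elimination nor epimerisation can follow and the cis-diol is untouched.

Step 8
Reactants: 13 methyl ester cis-1,2-diol
Product: 16 methyl epoxy ester (oxirane on the face opposite C3–O and C6–O), via cyclic orthoacetate 14 (not isolated), via bromo acetate 15 (not isolated)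
Conditions: MeC(OMe)3, PPTS (cat.), CH2Cl2, rt; AcBr, Et3N (cat.), CH2Cl2, 0 °C; K2CO3, MeOH, rt
Reagents that add atoms: none
Why: One-pot cis-diol-to-epoxide conversion through a cyclic orthoester and its acetoxonium ion; bromide opens the ion at the secondary C2 with inversion (C1 is tertiary and deactivated by the ester), and methanolysis of the C1 acetate lets the alkoxide displace bromide with a second inversion, so the oxirane lies on the face the diol occupied.

Step 9
Reactants: 16 methyl epoxy ester
Product: 18 epoxy aldehyde, via aluminium hemiacetal 17 (not isolated)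
Conditions: i-Bu2AlH, CH2Cl2, −78 °C; then MeOH, aq. KNaC4H4O6
Reagents that add atoms: none
Why: Low-temperature partial reduction of a glycidic ester; the aluminium hemiacetal is stabilised by the adjacent oxirane oxygen and collapses to the aldehyde only on work-up, and C1 has no hydrogen, so the aldehyde cannot epimerise.

Step 10
Reactants: 19 geranyl acetate
Product: 20 (2E)-5-[(2R)-3,3-dimethyloxiran-2-yl]-3-methylpent-2-en-1-yl acetate
Conditions: D-fructose-derived Shi ketone (30 mol %), KHSO5 (as Oxone), K2CO3, Bu4NHSO4 (cat.), MeCN/CH2(OMe)2/aq. Na2B4O7 buffer, 0 °C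
Reagents that add atoms: potassium peroxymonosulfate, [K+].[O-]S(=O)(=O)OO
Why: Shi asymmetric epoxidation oxidises the electron-rich 6,7-alkene (the 2,3-alkene is deactivated by the allylic acetate) through the spiro dioxirane transition state, which should give the R epoxide.

Step 11
Reactants: 20 (2E)-5-[(2R)-3,3-dimethyloxiran-2-yl]-3-methylpent-2-en-1-yl acetate
Product: 21 [(1'S,3'R)-3'-hydroxy-2',2'-dimethyl-6'-methylidenecyclohexyl]methyl acetate
Conditions: Cp2TiCl2 (2.2 equiv), Mn, THF, rt; then aq. HCl
Reagents that add atoms: none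
Why: Radical epoxy-polyene cyclisation mediated by trivalent titanium; homolytic opening gives the tertiary radical, 6-endo closure through a chair with the titanoxy and acetoxymethyl groups equatorial sets C1' cis to C3'–O, and the new tertiary radical is trapped by a second Cp2TiCl and undergoes β-hydride elimination to the exocyclic alkene.

Step 12
Reactants: 21 [(1'S,3'R)-3'-hydroxy-2',2'-dimethyl-6'-methylidenecyclohexyl]methyl acetate
Product: 22 [(1'S,3'R)-3'-(tert-butyldimethylsilyloxy)-2',2'-dimethyl-6'-methylidenecyclohexyl]methyl acetate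
Conditions: TBSOTf, 2,6-lutidine, CH2Cl2, −78 → 0 °C
Reagents that add atoms: tert-butyldimethylsilyl trifluoromethanesulfonate, CC(C)(C)[Si](C)(C)OS(=O)(=O)C(F)(F)F
Why: Silyl ether formation; the triflate is needed for the hindered neopentyl-type secondary alcohol.

Step 13
Reactants: 22 [(1'S,3'R)-3'-(tert-butyldimethylsilyloxy)-2',2'-dimethyl-6'-methylidenecyclohexyl]methyl acetate
Product: 23 [(1'S,3'R)-3'-(tert-butyldimethylsilyloxy)-2',2'-dimethyl-6'-methylidenecyclohexyl]methanol
Conditions: K2CO3 (cat.), MeOH, rt
Reagents that add atoms: none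
Why: Base-catalysed transesterification removes the acetate; the secondary silyl ether is stable to K2CO3 in methanol.

Step 14
Reactants: 23 [(1'S,3'R)-3'-(tert-butyldimethylsilyloxy)-2',2'-dimethyl-6'-methylidenecyclohexyl]methanol
Product: 24 1-phenyl-1H-tetrazol-5-yl sulfide of 23
Conditions: 1-phenyl-1H-tetrazole-5-thiol, PPh3, DIAD, THF, 0 °C → rt
Reagents that add atoms: 1-phenyl-1H-tetrazole-5-thiol, Sc1nnnn1-c1ccccc1
Why: Mitsunobu thioetherification of the primary alcohol with the acidic tetrazole thiol; the stereocentres are not involved.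

Step 15
Reactants: 24 1-phenyl-1H-tetrazol-5-yl sulfide
Product: 25 1-phenyl-1H-tetrazol-5-yl sulfone
Conditions: (NH4)6Mo7O24·4H2O (cat.), 30 % H2O2, EtOH, 0 °C → rt
Reagents that add atoms: hydrogen peroxide, OO
Why: Molybdate-catalysed peroxide oxidation of sulfide to sulfone; the unactivated 1,1-disubstituted alkene should not be epoxidised under these conditions.

Step 16
Reactants: 26 prop-2-yn-1-ol
Product: 28 (2Z)-3-iodo-2-methylprop-2-en-1-ol, via alkenylmagnesium 27 (not isolated)
Conditions: MeMgBr, CuI (10 mol %), Et2O, −10 °C → rt; then I2, −78 → 0 °C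
Reagents that add atoms: methylmagnesium bromide, C[Mg]Br; iodine, II
Why: Copper-catalysed anti-carbomagnesiation of propargyl alcohol; the magnesium alkoxide directs methyl to C2 and magnesium to C3 cis to the CH2O group, and iodinolysis with retention gives the Z vinyl iodide.

Step 17
Reactants: 28 (2Z)-3-iodo-2-methylprop-2-en-1-ol
Product: 29 (2Z)-3-iodo-2-methylprop-2-enal
Conditions: MnO2, CH2Cl2, rt, dark
Reagents that add atoms: none
Why: Allylic oxidation with MnO2 under neutral conditions should give the enal without Z-to-E isomerisation; the aldehyde is used at once.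

Step 18
Reactants: 25 1-phenyl-1H-tetrazol-5-yl sulfone; 29 (2Z)-3-iodo-2-methylprop-2-enal
Product: 30 (1Z,3E)-1-iodo-2-methyl-4-[(1'S,3'R)-3'-(tert-butyldimethylsilyloxy)-2',2'-dimethyl-6'-methylidenecyclohexyl]buta-1,3-diene
Conditions: KN(SiMe3)2, THF, −78 °C; then 29, −78 °C → rt
Reagents that add atoms: none
Why: Julia–Kocienski olefination; addition of the metalated tetrazolyl sulfone to the enal, Smiles rearrangement and loss of SO2 should give the new C7=C8 alkene with E geometry, while the preformed Z vinyl iodide at C9=C10 is carried through unchanged.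

Step 19
Reactants: 30 dienyl iodide; 18 epoxy aldehyde
Product: 32 tris-silylated (11S)-carbinol, via dienyllithium 31 (not isolated)
Conditions: t-BuLi (2 equiv), Et2O, −78 °C; then 18, −78 °C
Reagents that add atoms: none
Why: Iodine–lithium exchange (alkene geometry is retained at −78 °C) followed by 1,2-addition to the non-enolisable epoxy aldehyde; C11 is set by Felkin–Anh control, the nucleophile entering anti to the C1–O bond of the oxirane with the carbonyl oxygen turned away from the C6 silyloxy group, which should give the anti epoxy alcohol (11S).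

Step 20
Reactants: 32 tris-silylated (11S)-carbinol
Product: 33 CNP0357844.1
Conditions: HF·pyridine, pyridine, THF, 0 °C → rt
Reagents that add atoms: none
Why: Fluoride-mediated global desilylation removes the two silyl ethers and the silylene in one operation; buffering with pyridine protects the oxirane and the dienylic alcohol.

**Compound list**

1 | 1,3-dihydroxyacetone | OCC(=O)CO | starting material
2 | 2,2-di-tert-butyl-1,3,2-dioxasilinan-5-one | O=C1CO[Si](C(C)(C)C)(C(C)(C)C)OC1 | intermediate
3 | diethyl (cyanomethyl)phosphonate | CCOP(=O)(CC#N)OCC | starting material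
4 | 2-(2,2-di-tert-butyl-1,3,2-dioxasilinan-5-ylidene)acetonitrile | N#CC=C1CO[Si](C(C)(C)C)(C(C)(C)C)OC1 | intermediate
5 | N-(diisobutylalumanyl)imine of aldehyde 6 | CC(C)C[Al](CC(C)C)N=CC=C1CO[Si](C(C)(C)C)(C(C)(C)C)OC1 | intermediate
6 | 2-(2,2-di-tert-butyl-1,3,2-dioxasilinan-5-ylidene)acetaldehyde | O=CC=C1CO[Si](C(C)(C)C)(C(C)(C)C)OC1 | intermediate
7 | 2,2-di-tert-butyl-5-[(E)-2-(tert-butyldimethylsilyloxy)ethenyl]-4H-1,3,2-dioxasiline | CC(C)(C)[Si]1(C(C)(C)C)OCC(=CO1)/C=C/O[Si](C)(C)C(C)(C)C | intermediate
8 | hydroxypyruvic acid | OCC(=O)C(O)=O | starting material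
9 | oxazolidin-2-one | O=C1NCCO1 | starting material
10 | 4-(1H-imidazole-1-carbonyl)-1,3-dioxol-2-one | O=C1OC=C(O1)C(=O)n1ccnc1 | intermediate
11 | 3-(2-oxo-1,3-dioxole-4-carbonyl)oxazolidin-2-one | O=C1OC=C(O1)C(=O)N1CCOC1=O | intermediate
12 | ring B cycloadduct: imide on C1, cyclic carbonate on C1/C2 (one face), silylene on C3–O/C4–CH2O and TBS ether on C6 (other face) | O=C(N1CCOC1=O)[C@]23OC(=O)O[C@H]2[C@@H]4O[Si](C(C)(C)C)(C(C)(C)C)OCC4=C[C@@H]3O[Si](C)(C)C(C)(C)C | intermediate
13 | methyl ester cis-1,2-diol | COC(=O)[C@]1(O)[C@@H](O)[C@@H]2O[Si](C(C)(C)C)(C(C)(C)C)OCC2=C[C@@H]1O[Si](C)(C)C(C)(C)C | intermediate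
14 | C1/C2 cyclic methyl orthoacetate of 13 | COC(=O)[C@]12OC(C)(OC)O[C@H]1[C@@H]3O[Si](C(C)(C)C)(C(C)(C)C)OCC3=C[C@@H]2O[Si](C)(C)C(C)(C)C | intermediate
15 | C1-acetoxy C2-bromo ester (bromine trans to the acetate) | COC(=O)[C@]1(OC(C)=O)[C@H](Br)[C@@H]2O[Si](C(C)(C)C)(C(C)(C)C)OCC2=C[C@@H]1O[Si](C)(C)C(C)(C)C | intermediate
16 | methyl epoxy ester | COC(=O)[C@]12O[C@H]1[C@@H]3O[Si](C(C)(C)C)(C(C)(C)C)OCC3=C[C@@H]2O[Si](C)(C)C(C)(C)C | intermediate
17 | diisobutylaluminium methyl hemiacetal of 18 | COC(O[Al](CC(C)C)CC(C)C)[C@]12O[C@H]1[C@@H]3O[Si](C(C)(C)C)(C(C)(C)C)OCC3=C[C@@H]2O[Si](C)(C)C(C)(C)C | intermediate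
18 | epoxy aldehyde | O=C[C@]12O[C@H]1[C@@H]3O[Si](C(C)(C)C)(C(C)(C)C)OCC3=C[C@@H]2O[Si](C)(C)C(C)(C)C | intermediate
19 | geranyl acetate | CC(=O)OC/C=C(\C)CCC=C(C)C | starting material
20 | (2E)-5-[(2R)-3,3-dimethyloxiran-2-yl]-3-methylpent-2-en-1-yl acetate | CC(=O)OC/C=C(\C)CC[C@H]1OC1(C)C | intermediate
21 | [(1'S,3'R)-3'-hydroxy-2',2'-dimethyl-6'-methylidenecyclohexyl]methyl acetate | C=C1CC[C@@H](O)C(C)(C)[C@H]1COC(C)=O | intermediate
22 | [(1'S,3'R)-3'-(tert-butyldimethylsilyloxy)-2',2'-dimethyl-6'-methylidenecyclohexyl]methyl acetate | C=C1CC[C@@H](O[Si](C)(C)C(C)(C)C)C(C)(C)[C@H]1COC(C)=O | intermediate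
23 | [(1'S,3'R)-3'-(tert-butyldimethylsilyloxy)-2',2'-dimethyl-6'-methylidenecyclohexyl]methanol | C=C1CC[C@@H](O[Si](C)(C)C(C)(C)C)C(C)(C)[C@H]1CO | intermediate
24 | 1-phenyl-1H-tetrazol-5-yl sulfide of 23 | C=C1CC[C@@H](O[Si](C)(C)C(C)(C)C)C(C)(C)[C@H]1CSc1nnnn1-c1ccccc1 | intermediate
25 | 1-phenyl-1H-tetrazol-5-yl sulfone | C=C1CC[C@@H](O[Si](C)(C)C(C)(C)C)C(C)(C)[C@H]1CS(=O)(=O)c1nnnn1-c1ccccc1 | intermediate
26 | prop-2-yn-1-ol | OCC#C | starting material
27 | (Z)-3-(bromomagnesio)-2-methylprop-2-en-1-olate magnesium bromide | Br[Mg]/C=C(/C)CO[Mg]Br | intermediate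
28 | (2Z)-3-iodo-2-methylprop-2-en-1-ol | OC/C(C)=C\I | intermediate
29 | (2Z)-3-iodo-2-methylprop-2-enal | O=C/C(C)=C\I | intermediate
30 | (1Z,3E)-1-iodo-2-methyl-4-[(1'S,3'R)-3'-(tert-butyldimethylsilyloxy)-2',2'-dimethyl-6'-methylidenecyclohexyl]buta-1,3-diene | C=C1CC[C@@H](O[Si](C)(C)C(C)(C)C)C(C)(C)[C@H]1/C=C/C(C)=C\I | intermediate
31 | (1Z,3E)-dienyllithium from 30 | C=C1CC[C@@H](O[Si](C)(C)C(C)(C)C)C(C)(C)[C@H]1/C=C/C(C)=C\[Li] | intermediate
32 | tris-silylated (11S)-carbinol (TBS on C3'–O and C6–O, silylene on C3–O/C4–CH2O) | C=C1CC[C@@H](O[Si](C)(C)C(C)(C)C)C(C)(C)[C@H]1/C=C/C(C)=C\[C@H](O)[C@]12O[C@H]1[C@@H]3O[Si](C(C)(C)C)(C(C)(C)C)OCC3=C[C@@H]2O[Si](C)(C)C(C)(C)C | intermediate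
33 | CNP0357844.1 | C=C1CC[C@@H](O)C(C)(C)[C@H]1/C=C/C(C)=C\[C@H](O)[C@]12O[C@H]1[C@H](O)C(CO)=C[C@@H]2O | target

**Count**

Total step count: 20. Longest linear sequence: 10 steps (steps 1–4, 6–9, 19 and 20).

**Steps most likely to fail**

1. Step 6 (cycloaddition). What may go wrong: loss of regiocontrol between the two oxygenated diene termini, exo instead of endo approach of the acyl group, insufficient discrimination of the two dienophile faces, or arrest after the first C–C bond (conjugate addition of the silyl dienol ether without ring closure). The fallback sets out from diene 7 and rejoins the route at epoxy ester 16, so steps 7 and 8 are not needed. Diene 7 would be combined with the known dienophile 3-[(E)-3-acetoxyprop-2-enoyl]oxazolidin-2-one under the same [Cu{(R,R)-t-Bu-box}](SbF6)2 catalysis, a substrate class for which this catalysis is established, to give the acetoxy imide adduct F1 (C3 and C6 set by the catalyst, C1–H, C2–OAc). DBU in CH2Cl2 would eliminate acetic acid (E1cB) to the cyclohexa-1,4-dienyl imide F2. NaOMe in MeOH at −20 °C would give the methyl dienoate F3. Nucleophilic epoxidation with t-BuOOLi (THF, −78 → 0 °C), the peroxide entering C2 anti to the C3 and C6 silyloxy groups, would then give 16.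

2. Step 19 (C10–C11 bond). What may go wrong: attack on the other face of the aldehyde (approach past C2–H with the carbonyl anti to the oxirane oxygen), giving the 11R epimer or a mixture. The fallback sets out from the C11-epimeric material of step 19 (32 with its epimer) and returns at 32. Dess–Martin oxidation (NaHCO3, CH2Cl2, 0 °C) would give the dienone F4. This would be reduced at once at −78 °C by Corey–Bakshi–Shibata reduction (catecholborane, the oxazaborolidine enantiomer that delivers hydride to the Re face of C11), so that C11 is set by the reagent and not by the substrate.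

3. Step 8 (diol to oxirane). What may go wrong: slow or misdirected bromide opening of the acetoxonium ion at the hindered C2, or hydrolysis of the ion back to a hydroxy acetate. The fallback sets out from diol 13 and returns at 16. The secondary C2–OH would be triflated selectively (Tf2O, pyridine, CH2Cl2, −30 °C) to the C2 triflate F5. Bu4NBr (toluene, rt) would displace the triflate with inversion to give the trans bromohydrin F6; anti elimination is not available, because C1 has no hydrogen and C3–H is syn to the leaving group. K2CO3 in MeOH would then close the oxirane to 16.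

**Further compounds**

F1 | step 6 | acetoxy imide adduct (C1–H, C2–OAc trans to the acyl group) | O=C(N1CCOC1=O)[C@@H]1[C@@H](OC(C)=O)[C@@H]2O[Si](C(C)(C)C)(C(C)(C)C)OCC2=C[C@@H]1O[Si](C)(C)C(C)(C)C
F2 | step 6 | cyclohexa-1,4-dienyl imide | O=C(N1CCOC1=O)C1=C[C@@H]2O[Si](C(C)(C)C)(C(C)(C)C)OCC2=C[C@@H]1O[Si](C)(C)C(C)(C)C
F3 | step 6 | methyl cyclohexa-1,4-diene-1-carboxylate | COC(=O)C1=C[C@@H]2O[Si](C(C)(C)C)(C(C)(C)C)OCC2=C[C@@H]1O[Si](C)(C)C(C)(C)C
F4 | step 19 | C11 dienone | C=C1CC[C@@H](O[Si](C)(C)C(C)(C)C)C(C)(C)[C@H]1/C=C/C(C)=C\C(=O)[C@]12O[C@H]1[C@@H]3O[Si](C(C)(C)C)(C(C)(C)C)OCC3=C[C@@H]2O[Si](C)(C)C(C)(C)C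
F5 | step 8 | C2 triflate of diol 13 | COC(=O)[C@]1(O)[C@@H](OS(=O)(=O)C(F)(F)F)[C@@H]2O[Si](C(C)(C)C)(C(C)(C)C)OCC2=C[C@@H]1O[Si](C)(C)C(C)(C)C
F6 | step 8 | trans C2 bromohydrin | COC(=O)[C@]1(O)[C@H](Br)[C@@H]2O[Si](C(C)(C)C)(C(C)(C)C)OCC2=C[C@@H]1O[Si](C)(C)C(C)(C)C
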